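Early on, in the grey run (the flask you asked about), watch target come down from 14.2% at 30.0 h. From 60.0 h to 192 h its readings average 10.3%, and the last of them already stands at the asked time, so that average is my quick number for now.

all flasks: starting material 0.10 M

| run | coupling partner | protic impurity | temperature | remark | time |
|---|---|---|---|---|---|
| grey | 0.15 M | 0.10 M | 70 °C | the very flask that is asked about, followed so far |  |
| teal | 0.15 M | 0.15 M | 55 °C | run made earlier |  |
| flask | 0.150 M | 0.100 M | 70 °C |  | 8.0 d |

| grey: time / h | grey: target / % | teal: time / h | teal: target / % |
|---|---|---|---|
| 30.0 | 14.2 | 6.00 | 33.1 |
| 60.0 | 10.9 | 12.0 | 30.3 |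
| 72.0 | 10.4 | 15.0 | 29.0 |
| 120 | 10.9 | 25.0 | 21.9 |
| 144 | 9.0 | 30.0 | 19.9 |
| 192 | 10.1 | 40.0 | 16.7 |

(each reading ± 0.5 percentage points)

- target, in percent of the starting material first charged, at 8.0 d
- the remedy with the largest gain of target, or "none" below 2 percentage points (south-west / north-east / west / south / none)
- target present, with what was taken out counted in, in percent of the starting material first charged, after west
- target present, with what was taken out counted in, in percent of the starting material first charged, after south

- south-west: at 8.0 d take out 90% of the target then present, then wait 4.0 d
- north-east: change nothing and wait 4.0 d more
- west: at 8.0 d raise the temperature by 25 K, then wait 4.0 d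
- south: at 8.0 d add coupling partner, 100% of the amount charged, then wait 4.0 d

- what is taken out of target is counted as made
- steps under discussion: starting material + coupling partner <-> target; starting material + coupling partner <-> isomer of the product A; coupling partner + protic impurity -> quenched reagent; target <-> isomer of the product B
- additions bring no volume worth counting

Freeze what stops moving. Quenching takes one partner per impurity and gives nothing back, so if the whole impurity charge is quenched, the partner available for binding is the surplus, charge minus impurity: 0.0500 M in this flask, against 0.10 M of starting material. That puts a cap near 50.0% on bound starting material, with the surplus as limiting reagent. The teal run charges partner and impurity alike, so it has no surplus, and its target is still sinking at 16.7% at 40.0 h.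

Carry one number, the target share, meaning resting target divided by the cap: 0.205. At 70 °C, I take resting target as share times cap, and the cap as the whole charge once the surplus exceeds the starting material. South adds 0.150 M of partner, lifting the surplus to 0.200 M, more than the starting material, so I reckon 20.5% of target. That costs one subtraction and two divisions.

Your forecast says 10.1% now, south as best, 8% after west and 21% after south, and of south it says that “fresh partner survives and pushes remaining starting material into products”. On south, my figure and yours lie close.

The flask gives 9.67%, best south with a gain of 11 percentage points, 12.0% after west and 20.4% after south.

    starting material + coupling partner ⇌ target (K = 19.0 /M, k = 4.10 /M/h, Ea = 59.0 kJ/mol, ΔH = 17.0 kJ/mol)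
    starting material + coupling partner ⇌ isomer of the product A (K = 63.0 /M, k = 2.00 /M/h, Ea = 88.0 kJ/mol, ΔH = 5.00 kJ/mol)
    coupling partner + protic impurity → quenched reagent (k = 1.40 /M/h, Ea = 63.0 kJ/mol)
    target ⇌ isomer of the product B (K = 0.110, k = 0.340 /h, Ea = 96.0 kJ/mol, ΔH = −35.0 kJ/mol)
    (constants at 70 °C)

After south this flask gives 20.4%, where the share of 0.205 gave me 20.5%. Now take the same flask with 0.26 M of coupling partner. Its surplus is 0.160 M, more than the starting material, so the cap is the whole charge and the share gives 20.5%. At 192 h that neighbour holds 19.5% target, with 64.5% as isomer of the product A.

The numbers in the tables stem from a simulated flask with constants of no real substance, and the scatter is random.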